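**Retrosynthetic overview**

1. Feature: in the carbocycle of unit B (C4a–C5–C6–C7–C8–C8a, fused to the pyranone), C5–OH and C6–O form a trans ketol pair between pyranone carbon C4a and a C7 carbonyl, and C8 sits between that carbonyl and pyranone carbon C8a, so it is acidic and can correct itself.
2. Target ⇐ O-debenzylation at C6 ⇐ 5,7-syn reduction of the C7 ketone ⇐ amine-catalysed aldol closure C6→C5 (carbocycle formed last) of a 3-formyl-4-pyranone carrying a racemic 1-aryloxy-3-benzyloxy-2-oxopropyl chain on C2.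
3. Chain: aldehyde unmasked from a dimethyl acetal; C8–OAr by Rh2(OAc)4 O–H insertion of the unit A phenol into an α-diazo ketone; C8–C7 by lateral Claisen acylation of 3-(dimethoxymethyl)-2-methyl-6-(2-phenylethyl)-4-pyranone with methyl benzyloxyacetate.
4. Pyranone ring of unit B: acylketene (from acylated Meldrum's acid) plus the pyrrolidine enamine of ethyl acetoacetate, which fixes CH3 at C2 and the future C5 carbon (ester, then CH2OH, CHO, acetal) at C3. Unit A chromone: C-acylation of the acetophenone and cyclodehydration.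
5. Order of ring formation: chromone ring of unit A, pyranone ring of unit B, carbocycle of unit B.

Key step: step 12

Remark: 1-(2,5-dihydroxy-4-methoxyphenyl)ethanone and ethyl (2E)-3-(pyrrolidin-1-yl)but-2-enoate are taken as purchasable; because an enol partner carrying an acetal would lose methanol by β-elimination, the future C5 carbon enters the pyranone as an ester and is adjusted to the acetal in steps 5 to 7.

**Route**

Step 1
Reactants: 1 1-(2,5-dihydroxy-4-methoxyphenyl)ethanone; 2 3-phenylpropanoyl chloride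
Product: 3 1-(2,5-dihydroxy-4-methoxyphenyl)-5-phenylpentane-1,3-dione
Conditions: LiN(SiMe3)2 (4 equiv), THF, −78 °C; then 2, −78 °C → rt; aq. HCl
Reagents that add atoms: none
Why: Crossed Claisen-type C-acylation of the polylithiated hydroxyacetophenone (two phenoxides and the ketone enolate), in which the enolate carbon is the most nucleophilic site and the acid chloride is the limiting reagent.

Step 2
Reactants: 3 1-(2,5-dihydroxy-4-methoxyphenyl)-5-phenylpentane-1,3-dione
Product: 4 6-hydroxy-7-methoxy-2-(2-phenylethyl)-4H-chromen-4-one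
Conditions: cat. H2SO4, AcOH, 95 °C
Reagents that add atoms: none
Why: Acid-catalysed cyclodehydration of the 2-hydroxyaryl β-diketone (the closing step of the Baker–Venkataraman chromone synthesis), which leaves the methyl ether and the second phenol untouched.

Step 3
Reactants: 5 Meldrum's acid (2,2-dimethyl-1,3-dioxane-4,6-dione); 2 3-phenylpropanoyl chloride
Product: 6 5-(1-hydroxy-3-phenylpropylidene)-2,2-dimethyl-1,3-dioxane-4,6-dione
Conditions: pyridine, CH2Cl2, 0 °C → rt
Reagents that add atoms: none
Why: Oikawa–Yonemitsu C-acylation of Meldrum's acid gives the enolised acyl derivative, a storable precursor of the acylketene.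

Step 4
Reactants: 6 5-(1-hydroxy-3-phenylpropylidene)-2,2-dimethyl-1,3-dioxane-4,6-dione; 7 ethyl (2E)-3-(pyrrolidin-1-yl)but-2-enoate
Product: 10 ethyl 2-methyl-4-oxo-6-(2-phenylethyl)-4H-pyran-3-carboxylate, via acylketene 8 (not isolated), via aminal 9 (not isolated)
Conditions: PhMe, 90 °C (6 in slight excess); then p-TsOH·H2O, THF, rt
Reagents that add atoms: none
Why: Thermolysis of 6 releases acetone and CO2 to give acylketene 8, which is C-acylated by the tertiary enamine and closes through its enol oxygen onto the iminium carbon (formal [4+2] cyclocondensation of an acylketene with an enamine, the known route from diketene or acylated Meldrum's acids to γ-pyrones), and acid then expels pyrrolidine from aminal 9, so that the methyl group at C2 and the ester at C3 are placed without regiochemical ambiguity.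

Step 5
Reactants: 10 ethyl 2-methyl-4-oxo-6-(2-phenylethyl)-4H-pyran-3-carboxylate
Product: 11 3-(hydroxymethyl)-2-methyl-6-(2-phenylethyl)-4H-pyran-4-one
Conditions: i-Bu2AlH (2.5 equiv), CH2Cl2, −78 °C; aq. potassium sodium tartrate
Reagents that add atoms: none
Why: Ester reduction with i-Bu2AlH at low temperature should take the ester to the primary alcohol while the γ-pyranone carbonyl, a doubly vinylogous ester, is left.

Step 6
Reactants: 11 3-(hydroxymethyl)-2-methyl-6-(2-phenylethyl)-4H-pyran-4-one
Product: 12 2-methyl-4-oxo-6-(2-phenylethyl)-4H-pyran-3-carbaldehyde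
Conditions: Dess–Martin periodinane, CH2Cl2, 0 °C → rt
Reagents that add atoms: none
Why: Dess–Martin oxidation of the primary allylic-type alcohol stops at the aldehyde under mild, non-basic conditions.

Step 7
Reactants: 12 2-methyl-4-oxo-6-(2-phenylethyl)-4H-pyran-3-carbaldehyde
Product: 13 3-(dimethoxymethyl)-2-methyl-6-(2-phenylethyl)-4H-pyran-4-one
Conditions: HC(OMe)3, MeOH, cat. p-TsOH, rt
Reagents that add atoms: trimethyl orthoformate, COC(OC)OC; methanol, CO
Why: Acid-catalysed acetalisation masks the aldehyde as a non-electrophilic group that should survive the strong base, diazo transfer and carbenoid steps.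

Step 8
Reactants: 13 3-(dimethoxymethyl)-2-methyl-6-(2-phenylethyl)-4H-pyran-4-one; 14 methyl 2-(benzyloxy)acetate
Product: 15 1-(benzyloxy)-3-[3-(dimethoxymethyl)-4-oxo-6-(2-phenylethyl)-4H-pyran-2-yl]propan-2-one
Conditions: LiN(SiMe3)2 (2.2 equiv), THF, −78 °C; then 14, −78 → −30 °C; AcOH
Reagents that add atoms: none
Why: Lateral (vinylogous) deprotonation of the 2-methyl group, kinetically preferred over the 6-CH2 and helped by lithium coordination to the neighbouring acetal oxygens, is followed by Claisen acylation with the ester, and the second equivalent of base stores the more acidic product as its enolate so that over-addition is prevented.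

Step 9
Reactants: 15 1-(benzyloxy)-3-[3-(dimethoxymethyl)-4-oxo-6-(2-phenylethyl)-4H-pyran-2-yl]propan-2-one
Product: 16 1-(benzyloxy)-3-diazo-3-[3-(dimethoxymethyl)-4-oxo-6-(2-phenylethyl)-4H-pyran-2-yl]propan-2-one
Conditions: p-ABSA, DBU, MeCN, 0 °C → rt
Reagents that add atoms: 4-acetamidobenzenesulfonyl azide (p-ABSA), CC(=O)Nc1ccc(cc1)S(=O)(=O)N=[N+]=[N-]
Why: Regitz diazo transfer to the methylene activated by both the ketone and the pyranone (a vinylogous 1,3-dicarbonyl), the benzyloxy-bearing α′-CH2 being far less acidic.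

Step 10
Reactants: 16 1-(benzyloxy)-3-diazo-3-[3-(dimethoxymethyl)-4-oxo-6-(2-phenylethyl)-4H-pyran-2-yl]propan-2-one; 4 6-hydroxy-7-methoxy-2-(2-phenylethyl)-4H-chromen-4-one
Product: 17 1-(benzyloxy)-3-[3-(dimethoxymethyl)-4-oxo-6-(2-phenylethyl)-4H-pyran-2-yl]-3-{[7-methoxy-4-oxo-2-(2-phenylethyl)-4H-chromen-6-yl]oxy}propan-2-one (racemic, stereocentre enolisable)
Conditions: Rh2(OAc)4 (2 mol %), 4 (1.3 equiv), CH2Cl2, rt → 40 °C, slow addition of 16
Reagents that add atoms: none
Why: Rh2(OAc)4-catalysed carbenoid O–H insertion into the phenol forms the C8–O aryl ether under neutral conditions, slow addition of 16 to an excess of 4 favouring it over capture of the carbenoid by the acetal or benzyl ether, and the new stereocentre is formed racemic and is deliberately left uncontrolled.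

Step 11
Reactants: 17 1-(benzyloxy)-3-[3-(dimethoxymethyl)-4-oxo-6-(2-phenylethyl)-4H-pyran-2-yl]-3-{[7-methoxy-4-oxo-2-(2-phenylethyl)-4H-chromen-6-yl]oxy}propan-2-one
Product: 18 2-[3-(benzyloxy)-1-{[7-methoxy-4-oxo-2-(2-phenylethyl)-4H-chromen-6-yl]oxy}-2-oxopropyl]-4-oxo-6-(2-phenylethyl)-4H-pyran-3-carbaldehyde (racemic)
Conditions: PPTS, acetone–H2O, 40 °C
Reagents that add atoms: water, O
Why: Mild acid-catalysed acetal hydrolysis, eased by the ring oxygen that stabilises the oxocarbenium ion through C2=C3, frees the aldehyde without touching the benzyl and aryl ethers; 18 may rest in part as the cyclic hemiacetal with the C7 enol, which should reopen under the conditions of step 12.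

Step 12
Reactants: 18 2-[3-(benzyloxy)-1-{[7-methoxy-4-oxo-2-(2-phenylethyl)-4H-chromen-6-yl]oxy}-2-oxopropyl]-4-oxo-6-(2-phenylethyl)-4H-pyran-3-carbaldehyde
Product: 20 6-{[(5S,6R,8R)-6-(benzyloxy)-5-hydroxy-4,7-dioxo-2-(2-phenylethyl)-5,6,7,8-tetrahydro-4H-chromen-8-yl]oxy}-7-methoxy-2-(2-phenylethyl)-4H-chromen-4-one, via proline enamine 19 (not isolated)
Conditions: D-proline (30 mol %), CHCl3–DMSO (4:1), rt
Reagents that add atoms: none
Why: Proposed new method: D-proline condenses with the C7 ketone to the (E)-enamine 19 towards C6 (an enamine towards C8 is unproductive, since its attack on the aldehyde would close a four-membered ring, and simply reverts), C6 adds to the pyranone aldehyde through the carboxylic-acid-bridged transition state to form C5–C6, and hydrolysis of the iminium ion returns the catalyst. The closest known reaction types are the proline-catalysed 6-enolendo aldol cyclisation of the Hajos–Parrish type and the proline aldol of O-protected hydroxyacetone; untested here are the pyranone aldehyde as acceptor, the ketone oxygenated on both α-carbons and the stereolabile C8. The carbocycle C4a–C5–C6–C7–C8–C8a closes in the 6-(enolendo)-exo-trig mode. C6 is set by the enamine face that carries the carboxylic acid, and C5 by the hydrogen bond that holds the aldehyde oxygen over the enamine nitrogen while the tether keeps C4a on the ring side, so that C5–OH and C6–OBn end up trans; with the (E)-enamine this sense of addition gives 5S,6R for D-proline (L-proline would give the mirror-image pair). C8 is not set in the bond-forming event but by epimerisation through the enol between the C7 carbonyl and the pyranone, and it should settle with the aryloxy group pseudo-axial, trans to C6–OBn and cis to C5–OH, where the C8–O bond avoids the eclipsed C7=O and ring-oxygen dipoles while C5–OH (hydrogen-bonded to C4=O) and C6–OBn stay equatorial. The step needs enamine formation at C6 only, which ring size secures, and survival of the β-hydroxy ketone, for which the neutral medium, room temperature and immediate reduction in step 13 are chosen.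

Step 13
Reactants: 20 6-{[(5S,6R,8R)-6-(benzyloxy)-5-hydroxy-4,7-dioxo-2-(2-phenylethyl)-5,6,7,8-tetrahydro-4H-chromen-8-yl]oxy}-7-methoxy-2-(2-phenylethyl)-4H-chromen-4-one
Product: 22 6-{[(5S,6R,7S,8S)-6-(benzyloxy)-5,7-dihydroxy-4-oxo-2-(2-phenylethyl)-5,6,7,8-tetrahydro-4H-chromen-8-yl]oxy}-7-methoxy-2-(2-phenylethyl)-4H-chromen-4-one, via diethylboron chelate 21 (not isolated)
Conditions: Et2BOMe, THF–MeOH (4:1), −78 °C; NaBH4, −78 °C; AcOH, then MeOH co-evaporation
Reagents that add atoms: none
Why: Narasaka–Prasad reduction, in which the diethylboron chelate 21 of the C5 oxygen and the C7 carbonyl is attacked by external hydride on the face opposite to the chelate bridge and to the pseudo-axial C8 aryloxy group (axial attack), should give the 5,7-syn diol with C7–OH cis to C8–OAr (7S), while both pyranone carbonyls are inert at −78 °C.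

Step 14
Reactants: 22 6-{[(5S,6R,7S,8S)-6-(benzyloxy)-5,7-dihydroxy-4-oxo-2-(2-phenylethyl)-5,6,7,8-tetrahydro-4H-chromen-8-yl]oxy}-7-methoxy-2-(2-phenylethyl)-4H-chromen-4-one
Product: 23 6-{[(5S,6R,7S,8S)-5,6,7-trihydroxy-4-oxo-2-(2-phenylethyl)-5,6,7,8-tetrahydro-4H-chromen-8-yl]oxy}-7-methoxy-2-(2-phenylethyl)-4H-chromen-4-one (CNP0125425.2)
Conditions: H2 (1 atm), 10% Pd/C, EtOAc–MeOH, rt
Reagents that add atoms: none
Why: Hydrogenolysis of the benzyl ether over Pd/C touches no stereocentre, and the vinylogous-ester double bonds of both pyranone rings and the aryl ethers are expected to survive at short reaction time.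

**Compound list**

1 | 1-(2,5-dihydroxy-4-methoxyphenyl)ethanone | CC(=O)c1cc(O)c(OC)cc1O | starting material
2 | 3-phenylpropanoyl chloride | O=C(Cl)CCc1ccccc1 | starting material
3 | 1-(2,5-dihydroxy-4-methoxyphenyl)-5-phenylpentane-1,3-dione | O=C(CC(=O)CCc2ccccc2)c1cc(O)c(OC)cc1O | intermediate
4 | 6-hydroxy-7-methoxy-2-(2-phenylethyl)-4H-chromen-4-one | COc1cc2oc(CCc3ccccc3)cc(=O)c2cc1O | intermediate
5 | Meldrum's acid (2,2-dimethyl-1,3-dioxane-4,6-dione) | CC1(C)OC(=O)CC(=O)O1 | starting material
6 | 5-(1-hydroxy-3-phenylpropylidene)-2,2-dimethyl-1,3-dioxane-4,6-dione | CC1(C)OC(=O)C(=C(O)CCc2ccccc2)C(=O)O1 | intermediate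
7 | ethyl (2E)-3-(pyrrolidin-1-yl)but-2-enoate | CCOC(=O)/C=C(\C)N1CCCC1 | starting material
8 | (3-phenylpropanoyl)ketene (5-phenylpent-1-ene-1,3-dione) | O=C=CC(=O)CCc1ccccc1 | intermediate
9 | ethyl 2-methyl-4-oxo-6-(2-phenylethyl)-2-(pyrrolidin-1-yl)-3,4-dihydro-2H-pyran-3-carboxylate | CCOC(=O)C1C(=O)C=C(CCc2ccccc2)OC1(C)N1CCCC1 | intermediate
10 | ethyl 2-methyl-4-oxo-6-(2-phenylethyl)-4H-pyran-3-carboxylate | CCOC(=O)c1c(C)oc(CCc2ccccc2)cc1=O | intermediate
11 | 3-(hydroxymethyl)-2-methyl-6-(2-phenylethyl)-4H-pyran-4-one | OCc1c(C)oc(CCc2ccccc2)cc1=O | intermediate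
12 | 2-methyl-4-oxo-6-(2-phenylethyl)-4H-pyran-3-carbaldehyde | O=Cc1c(C)oc(CCc2ccccc2)cc1=O | intermediate
13 | 3-(dimethoxymethyl)-2-methyl-6-(2-phenylethyl)-4H-pyran-4-one | COC(OC)c1c(C)oc(CCc2ccccc2)cc1=O | intermediate
14 | methyl 2-(benzyloxy)acetate | COC(=O)COCc1ccccc1 | starting material
15 | 1-(benzyloxy)-3-[3-(dimethoxymethyl)-4-oxo-6-(2-phenylethyl)-4H-pyran-2-yl]propan-2-one | COC(OC)c1c(CC(=O)COCc2ccccc2)oc(CCc2ccccc2)cc1=O | intermediate
16 | 1-(benzyloxy)-3-diazo-3-[3-(dimethoxymethyl)-4-oxo-6-(2-phenylethyl)-4H-pyran-2-yl]propan-2-one | COC(OC)c1c(C(=[N+]=[N-])C(=O)COCc2ccccc2)oc(CCc2ccccc2)cc1=O | intermediate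
17 | 1-(benzyloxy)-3-[3-(dimethoxymethyl)-4-oxo-6-(2-phenylethyl)-4H-pyran-2-yl]-3-{[7-methoxy-4-oxo-2-(2-phenylethyl)-4H-chromen-6-yl]oxy}propan-2-one, racemic | COc1cc2oc(CCc3ccccc3)cc(=O)c2cc1OC(C(=O)COCc1ccccc1)c1oc(CCc2ccccc2)cc(=O)c1C(OC)OC | intermediate
18 | 2-[3-(benzyloxy)-1-{[7-methoxy-4-oxo-2-(2-phenylethyl)-4H-chromen-6-yl]oxy}-2-oxopropyl]-4-oxo-6-(2-phenylethyl)-4H-pyran-3-carbaldehyde, racemic | COc1cc2oc(CCc3ccccc3)cc(=O)c2cc1OC(C(=O)COCc1ccccc1)c1oc(CCc2ccccc2)cc(=O)c1C=O | intermediate
19 | D-proline (E)-enamine of the C7 ketone of 18, double bond towards C6, (2R) at proline, C8 unassigned | COc1cc2oc(CCc3ccccc3)cc(=O)c2cc1OC(c1oc(CCc2ccccc2)cc(=O)c1C=O)/C(=C\OCc1ccccc1)N1CCC[C@@H]1C(O)=O | intermediate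
20 | 6-{[(5S,6R,8R)-6-(benzyloxy)-5-hydroxy-4,7-dioxo-2-(2-phenylethyl)-5,6,7,8-tetrahydro-4H-chromen-8-yl]oxy}-7-methoxy-2-(2-phenylethyl)-4H-chromen-4-one | COc1cc2oc(CCc3ccccc3)cc(=O)c2cc1O[C@@H]1c2oc(CCc3ccccc3)cc(=O)c2[C@H](O)[C@@H](OCc2ccccc2)C1=O | intermediate
21 | C5-O-diethylboron chelate (diethylborinate) of 20, (5S,6R,8R) | COc1cc2oc(CCc3ccccc3)cc(=O)c2cc1O[C@@H]1c2oc(CCc3ccccc3)cc(=O)c2[C@H](OB(CC)CC)[C@@H](OCc2ccccc2)C1=O | intermediate
22 | 6-{[(5S,6R,7S,8S)-6-(benzyloxy)-5,7-dihydroxy-4-oxo-2-(2-phenylethyl)-5,6,7,8-tetrahydro-4H-chromen-8-yl]oxy}-7-methoxy-2-(2-phenylethyl)-4H-chromen-4-one | COc1cc2oc(CCc3ccccc3)cc(=O)c2cc1O[C@@H]1c2oc(CCc3ccccc3)cc(=O)c2[C@H](O)[C@@H](OCc2ccccc2)[C@@H]1O | intermediate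
23 | 6-{[(5S,6R,7S,8S)-5,6,7-trihydroxy-4-oxo-2-(2-phenylethyl)-5,6,7,8-tetrahydro-4H-chromen-8-yl]oxy}-7-methoxy-2-(2-phenylethyl)-4H-chromen-4-one | COc1cc2oc(CCc3ccccc3)cc(=O)c2cc1O[C@@H]1c2oc(CCc3ccccc3)cc(=O)c2[C@H](O)[C@@H](O)[C@@H]1O | target

**Step count**

Total: 14 steps. Longest linear sequence: 12 steps (steps 3 to 14, from Meldrum's acid); steps 1 and 2 make the unit A phenol, which joins in step 10.

**Steps most likely to fail**

Step 12 (proposed new method). What may go wrong: poor facial selectivity of the enamine addition, sequestration of the catalyst by the aldehyde as an oxazolidinone, dehydration and aromatisation of the ketol, or C8 settling as the wrong epimer. Fallback with known chemistry: setting out from 18, the ring is closed without asymmetric induction under reversible, thermodynamically controlled amine-catalysed aldol conditions (pyrrolidine–AcOH, CHCl3, rt). This should give the same trans ketol as the racemate, that is 20 together with the mirror-image ketol ent-20 F1. The mixture is reduced as in step 13 to 22 and ent-22 F2, and the pair is resolved by preparative HPLC on a chiral stationary phase (amylose or cellulose tris(3,5-dimethylphenylcarbamate)). The route is rejoined at 22. This fallback replaces catalyst control by resolution; it does not correct an unfavourable C8 equilibrium.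

Step 10. What may go wrong: intramolecular capture of the rhodium carbenoid by an acetal oxygen (oxonium ylide formation) or insertion into the benzylic C–H of the benzyl ether, faster than the meeting with the phenol. Fallback: setting out from 15, the activated methylene is chlorinated (N-chlorosuccinimide, CH2Cl2, 0 °C) to 1-(benzyloxy)-3-chloro-3-[3-(dimethoxymethyl)-4-oxo-6-(2-phenylethyl)-4H-pyran-2-yl]propan-2-one F3. The chloride is then displaced by the phenoxide of 4 (K2CO3, acetone, rt), as is done with α-chloro β-dicarbonyl compounds. The route is rejoined at 17 and step 9 is dropped.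

Step 4. What may go wrong: the push–pull enamine may be too weak a nucleophile, so that the acylketene dimerises or is consumed by liberated pyrrolidine. Fallback: C-acylation and ring closure are separated. 4-Phenylbut-1-yne is lithiated (n-BuLi, THF, −78 °C) and carboxylated with CO2 to 5-phenylpent-2-ynoic acid F4, which oxalyl chloride (cat. DMF, CH2Cl2) converts to 5-phenylpent-2-ynoyl chloride F5. Setting out from 7, C-acylation with F5 (Et3N, CH2Cl2, 0 °C) gives ethyl 3-oxo-7-phenyl-2-[1-(pyrrolidin-1-yl)ethylidene]hept-4-ynoate F6. Aqueous HCl in THF hydrolyses the enamine, and the freed enol adds 6-endo to the ynone, which rejoins the route at 10.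

**Further compounds**

F1 | step 12 | ent-20, 6-{[(5R,6S,8S)-6-(benzyloxy)-5-hydroxy-4,7-dioxo-2-(2-phenylethyl)-5,6,7,8-tetrahydro-4H-chromen-8-yl]oxy}-7-methoxy-2-(2-phenylethyl)-4H-chromen-4-one | COc1cc2oc(CCc3ccccc3)cc(=O)c2cc1O[C@H]1c2oc(CCc3ccccc3)cc(=O)c2[C@@H](O)[C@H](OCc2ccccc2)C1=O
F2 | step 12 | ent-22, 6-{[(5R,6S,7R,8R)-6-(benzyloxy)-5,7-dihydroxy-4-oxo-2-(2-phenylethyl)-5,6,7,8-tetrahydro-4H-chromen-8-yl]oxy}-7-methoxy-2-(2-phenylethyl)-4H-chromen-4-one | COc1cc2oc(CCc3ccccc3)cc(=O)c2cc1O[C@H]1c2oc(CCc3ccccc3)cc(=O)c2[C@@H](O)[C@H](OCc2ccccc2)[C@H]1O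
F3 | step 10 | 1-(benzyloxy)-3-chloro-3-[3-(dimethoxymethyl)-4-oxo-6-(2-phenylethyl)-4H-pyran-2-yl]propan-2-one | COC(OC)c1c(C(Cl)C(=O)COCc2ccccc2)oc(CCc2ccccc2)cc1=O
F4 | step 4 | 5-phenylpent-2-ynoic acid | OC(=O)C#CCCc1ccccc1
F5 | step 4 | 5-phenylpent-2-ynoyl chloride | ClC(=O)C#CCCc1ccccc1
F6 | step 4 | ethyl 3-oxo-7-phenyl-2-[1-(pyrrolidin-1-yl)ethylidene]hept-4-ynoate | CCOC(=O)C(C(=O)C#CCCc1ccccc1)=C(C)N1CCCC1
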